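## Retrosynthetic overview

- Locants: C1 lactone carbonyl, C2H=C3 ring alkene, C25H2 ring OCH2, C4 carbinol, C5H2, C6H=C7, C24H2OH on C7. The route rests on reading the C4 carbinol and the C2=C3 bond of the furanone ring as the base-opened form of a C3–C4 oxirane lying β,γ to C1. In the ring-opened C25/C1 diol, the C25 hydroxyl is allylic to C3=C4 and can steer an asymmetric epoxidation that fixes C4.
- Butenolide ⇒ spiro β,γ-epoxy lactone (E1cB opening) ⇒ epoxy diol (oxidative lactonisation towards C1) ⇒ (E)-allylic 1,4-diol (Sharpless epoxidation) ⇒ α-alkylidene lactone (hydride reduction).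
- C3=C4 ⇒ cross-metathesis of a terminal alkene with 3-methylideneoxolan-2-one. C6=C7 ⇒ anti-carbomagnesiation of hex-5-en-2-yn-1-ol with homofarnesylmagnesium bromide, which comes from (2E,6E)-farnesol by one-carbon homologation (C15 + C1 gives the C16 unit from C8 to the chain terminus with its three methyl groups).
- Ring order: oxirane (step 10), then lactone ring (step 11); the oxirane is given up in step 12 and leaves the butenolide.

Key step: step 10

Remark: commercial farnesol is taken as the pure (2E,6E) isomer; the locants C1–C25 defined above are used throughout.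

## Route

Step 1
Reactants: 1 (2E,6E)-farnesol
Product: 2 (2E,6E)-farnesal
Conditions: TEMPO (10 mol%), PhI(OAc)2 (1.1 equiv), CH2Cl2, rt
Reagents that add atoms: none
Why: Oxoammonium oxidation (TEMPO/PhI(OAc)2) of a primary allylic alcohol stops at the aldehyde and, being neither strongly acidic nor basic, should leave the 2E geometry and the other alkenes untouched.

Step 2
Reactants: 2 (2E,6E)-farnesal
Product: 3 (3E,7E)-4,8,12-trimethyltrideca-1,3,7,11-tetraene
Conditions: Ph3PCH3Br, n-BuLi, THF, 0 °C to rt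
Reagents that add atoms: methyltriphenylphosphonium bromide, C[P+](c1ccccc1)(c1ccccc1)c1ccccc1.[Br-]
Why: Wittig methylenation of the enal with the unstabilised ylide adds the one extra carbon and should give the terminal diene without touching the existing E-alkenes.

Step 3
Reactants: 3 (3E,7E)-4,8,12-trimethyltrideca-1,3,7,11-tetraene
Product: 5 (3E,7E)-4,8,12-trimethyltrideca-3,7,11-trien-1-ol (homofarnesol), via B-homofarnesyl-9-BBN 4 (not isolated)
Conditions: 9-BBN (1.1 equiv), THF, 0 °C to rt; then aq. NaOH, H2O2, 0 °C to rt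
Reagents that add atoms: hydrogen peroxide, OO
Why: Hydroboration–oxidation with the bulky 9-BBN is selective for the monosubstituted terminus of the diene over the trisubstituted alkenes and places boron on C-1, so oxidation with retention should give the homoallylic primary alcohol.

Step 4
Reactants: 5 homofarnesol
Product: 6 (3E,7E)-1-bromo-4,8,12-trimethyltrideca-3,7,11-triene (homofarnesyl bromide)
Conditions: CBr4, PPh3, CH2Cl2, 0 °C
Reagents that add atoms: carbon tetrabromide, BrC(Br)(Br)Br
Why: Appel bromination displaces the alkoxyphosphonium ion by SN2 at a primary carbon under neutral conditions that spare the trisubstituted alkenes.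

Step 5
Reactants: 7 prop-2-yn-1-ol; 8 allyl bromide
Product: 9 hex-5-en-2-yn-1-ol
Conditions: CuI (10 mol%), K2CO3, n-Bu4NI (10 mol%), DMF, rt
Reagents that add atoms: none
Why: CuI-catalysed coupling of the terminal alkyne, as its copper acetylide, with allyl bromide under carbonate base forms the skipped enyne without protection of the hydroxyl.

Step 6
Reactants: 6 homofarnesyl bromide; 9 hex-5-en-2-yn-1-ol
Product: 13 (2E)-2-[(3E,7E)-4,8,12-trimethyltrideca-3,7,11-trien-1-yl]hexa-2,5-dien-1-ol, via homofarnesylmagnesium bromide 10 (not isolated), via chloromagnesium hexenynolate 11 (not isolated), via oxamagnesacycle 12 (not isolated)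
Conditions: 6, Mg turnings, THF, rt; separately 9 (1.3 equiv), iPrMgCl (1.3 equiv), THF, 0 °C; combine, CuI (10 mol%), Et2O–THF, 0 °C to rt; then H2O
Reagents that add atoms: none
Why: CuI-catalysed carbomagnesiation of a 2-alkyn-1-ol proceeds by alkoxide-directed anti addition, the alkyl group entering at the alkyne carbon next to the carbinol (C7) and magnesium at C6 within a five-membered O–Mg–C chelate, so protonation should leave the new chain cis to C5 and the CH2OH group trans to it (2E).

Step 7
Reactants: 13 dienol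
Product: 14 tert-butyl(dimethyl){[(2E)-2-[(3E,7E)-4,8,12-trimethyltrideca-3,7,11-trien-1-yl]hexa-2,5-dien-1-yl]oxy}silane
Conditions: TBSCl, imidazole, CH2Cl2, 0 °C to rt
Reagents that add atoms: tert-butyldimethylsilyl chloride, CC(C)(C)[Si](C)(C)Cl
Why: Imidazole-promoted silylation of the primary allylic alcohol masks C24–OH so that, after the later reduction, C25–OH is the only allylic hydroxyl.

Step 8
Reactants: 14 silyl ether; 15 3-methylideneoxolan-2-one
Product: 16 (3E)-3-[(3E,7E,11E)-4-{[tert-butyl(dimethyl)silyl]oxymethyl}-8,12,16-trimethylheptadeca-3,7,11,15-tetraen-1-ylidene]oxolan-2-one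
Conditions: 15 (5 equiv), second-generation Hoveyda–Grubbs catalyst (5 mol%), 2,6-dichloro-1,4-benzoquinone (10 mol%), CH2Cl2 (0.3 M), 40 °C
Reagents that add atoms: none
Why: Olefin cross-metathesis of a monosubstituted alkene with the methylene lactone is an established route to (E)-α-alkylidene butyrolactones; the quinone additive suppresses migration of the exocyclic alkene into the ring, the more stable E isomer (chain anti to the carbonyl) is expected, and excess 15 at high concentration is meant to outpace metathesis at the trisubstituted alkenes.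

Step 9
Reactants: 16 alkylidene lactone
Product: 18 (2E)-2-[(3E,7E,11E)-4-{[tert-butyl(dimethyl)silyl]oxymethyl}-8,12,16-trimethylheptadeca-3,7,11,15-tetraen-1-ylidene]butane-1,4-diol, via lactol 17 (not isolated)
Conditions: iBu2AlH (4.5 equiv), CH2Cl2, −78 to 0 °C; then aq. potassium sodium tartrate
Reagents that add atoms: none
Why: Excess iBu2AlH reduces the conjugated lactone in 1,2-fashion through the lactol to the 1,4-diol, which should leave the alkene geometry, the other alkenes and the silyl ether untouched.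

Step 10
Reactants: 18 allylic 1,4-diol
Product: 19 2-[(2R,3R)-3-[(2E,6E,10E)-3-{[tert-butyl(dimethyl)silyl]oxymethyl}-7,11,15-trimethylhexadeca-2,6,10,14-tetraen-1-yl]-2-(hydroxymethyl)oxiran-2-yl]ethan-1-ol
Conditions: Ti(OiPr)4 (1.0 equiv), D-(−)-diisopropyl tartrate (1.2 equiv), tBuOOH (2.0 equiv, anhydrous in decane), 4 Å molecular sieves, CH2Cl2, −25 °C; then H2O, filter through Celite
Reagents that add atoms: tert-butyl hydroperoxide, CC(C)(C)OO
Why: The C25 alkoxide of 18 and tBuOOH both bind the tetravalent titanium of the Ti(OiPr)4–tartrate complex, and the distal peroxide oxygen is passed to C3=C4 in one concerted, syn-stereospecific event, so the C3–O and C4–O bonds form together and the E geometry becomes the trans arrangement of C5 and C25 on the oxirane. The closest known reaction type is the Sharpless asymmetric epoxidation of 2,3-disubstituted (E)-allylic alcohols. The three-membered ring thus closes by oxygen-atom transfer to the alkene (a [2+1] closure), not by an intramolecular displacement. Both new stereocentres, C3 and C4, are set by the tartrate: D-(−)-tartrate converts (E)-2-alken-1-ols into (2R,3R)-epoxy alcohols, and since C25, C3 and C4 of 18 stand for C1, C2 and C3 of that model with the CIP ranks in the same order (the C2H2 group on C3 ranks lowest, as H does in the model), the (3R,4R)-oxirane of 19 is expected. The step must choose one face of one alkene out of five; only C3=C4 has a free allylic hydroxyl to hold it on titanium, the C24 oxygen is silylated, and the homoallylic C1 hydroxyl flanks the same alkene, so its much slower directed pathway may cost rate and some enantiomeric purity but cannot send the oxidant to another double bond. A full equivalent of Ti(OiPr)4 and tartrate is used because the 1,4-diol and the epoxy diol can both occupy the metal, and the low temperature protects the acid-sensitive 2,2-disubstituted oxirane.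

Step 11
Reactants: 19 epoxy diol
Product: 22 (2R,3R)-2-[(2E,6E,10E)-3-{[tert-butyl(dimethyl)silyl]oxymethyl}-7,11,15-trimethylhexadeca-2,6,10,14-tetraen-1-yl]-1,5-dioxaspiro[2.4]heptan-6-one, via hydroxy aldehyde 20 (not isolated), via lactol 21 (not isolated)
Conditions: TEMPO (20 mol%), PhI(OAc)2 (2.5 equiv), CH2Cl2, rt
Reagents that add atoms: none
Why: In this TEMPO/PhI(OAc)2 oxidative lactonisation of a 1,4-diol the oxoammonium salt should attack the unhindered C1 carbinol in preference to the neopentyl-type C25 carbinol on the fully substituted, inductively deactivated oxirane carbon, the C1 aldehyde closes to the five-membered lactol with the C25 oxygen and this is oxidised on to the lactone, with both stereocentres untouched.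

Step 12
Reactants: 22 spiro epoxy lactone
Product: 23 4-[(1R,3E,7E,11E)-4-{[tert-butyl(dimethyl)silyl]oxymethyl}-1-hydroxy-8,12,16-trimethylheptadeca-3,7,11,15-tetraen-1-yl]furan-2(5H)-one
Conditions: DBU (0.3 equiv), CH2Cl2, 0 °C; then aq. NH4Cl
Reagents that add atoms: none
Why: E1cB opening of a β,γ-epoxy carbonyl compound: DBU removes the acidic C2 proton and the enolate expels the strained C3–O bond, which creates the C2=C3 butenolide alkene and frees the C4 alkoxide with its C4–O bond, and hence the R configuration, intact; the C4 oxygen lies trans to C1 across C2=C3 and cannot translactonise.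

Step 13
Reactants: 23 silyl-protected hydroxy butenolide
Product: 24 Hippolide C (4-[(1R,3E,7E,11E)-1-hydroxy-4-(hydroxymethyl)-8,12,16-trimethylheptadeca-3,7,11,15-tetraen-1-yl]furan-2(5H)-one)
Conditions: HF·pyridine, pyridine, THF, 0 °C to rt
Reagents that add atoms: none
Why: Fluoride-mediated cleavage of the primary TBS ether with buffered HF·pyridine avoids basic conditions that could isomerise the γ-hydroxy butenolide and does not touch the carbinol stereocentre.

## Compound list

1 | (2E,6E)-farnesol | CC(C)=CCC/C(C)=C/CC/C(C)=C/CO | starting material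
2 | (2E,6E)-farnesal | CC(C)=CCC/C(C)=C/CC/C(C)=C/C=O | intermediate
3 | (3E,7E)-4,8,12-trimethyltrideca-1,3,7,11-tetraene | CC(C)=CCC/C(C)=C/CC/C(C)=C/C=C | intermediate
4 | 9-[(3E,7E)-4,8,12-trimethyltrideca-3,7,11-trien-1-yl]-9-borabicyclo[3.3.1]nonane (formed in the flask) | CC(C)=CCC/C(C)=C/CC/C(C)=C/CCB1C2CCCC1CCC2 | intermediate
5 | (3E,7E)-4,8,12-trimethyltrideca-3,7,11-trien-1-ol (homofarnesol) | CC(C)=CCC/C(C)=C/CC/C(C)=C/CCO | intermediate
6 | (3E,7E)-1-bromo-4,8,12-trimethyltrideca-3,7,11-triene | CC(C)=CCC/C(C)=C/CC/C(C)=C/CCBr | intermediate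
7 | prop-2-yn-1-ol | OCC#C | starting material
8 | allyl bromide | C=CCBr | starting material
9 | hex-5-en-2-yn-1-ol | C=CCC#CCO | intermediate
10 | [(3E,7E)-4,8,12-trimethyltrideca-3,7,11-trien-1-yl]magnesium bromide (formed in the flask) | CC(C)=CCC/C(C)=C/CC/C(C)=C/CC[Mg]Br | intermediate
11 | chloromagnesium hex-5-en-2-yn-1-olate (formed in the flask) | C=CCC#CCO[Mg]Cl | intermediate
12 | 3-(prop-2-en-1-yl)-4-[(3E,7E)-4,8,12-trimethyltrideca-3,7,11-trien-1-yl]-2,5-dihydro-1,2-oxamagnesole (formed in the flask) | CC(C)=CCC/C(C)=C/CC/C(C)=C/CCC1=C(CC=C)[Mg]OC1 | intermediate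
13 | (2E)-2-[(3E,7E)-4,8,12-trimethyltrideca-3,7,11-trien-1-yl]hexa-2,5-dien-1-ol | CC(C)=CCC/C(C)=C/CC/C(C)=C/CC/C(CO)=C\CC=C | intermediate
14 | tert-butyl(dimethyl){[(2E)-2-[(3E,7E)-4,8,12-trimethyltrideca-3,7,11-trien-1-yl]hexa-2,5-dien-1-yl]oxy}silane | CC(C)=CCC/C(C)=C/CC/C(C)=C/CC/C(CO[Si](C)(C)C(C)(C)C)=C\CC=C | intermediate
15 | 3-methylideneoxolan-2-one | C=C1CCOC1=O | starting material
16 | (3E)-3-[(3E,7E,11E)-4-{[tert-butyl(dimethyl)silyl]oxymethyl}-8,12,16-trimethylheptadeca-3,7,11,15-tetraen-1-ylidene]oxolan-2-one | CC(C)=CCC/C(C)=C/CC/C(C)=C/CC/C(CO[Si](C)(C)C(C)(C)C)=C\C/C=C1\CCOC1=O | intermediate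
17 | (3E)-3-[(3E,7E,11E)-4-{[tert-butyl(dimethyl)silyl]oxymethyl}-8,12,16-trimethylheptadeca-3,7,11,15-tetraen-1-ylidene]oxolan-2-ol (lactol, formed in the flask) | CC(C)=CCC/C(C)=C/CC/C(C)=C/CC/C(CO[Si](C)(C)C(C)(C)C)=C\C/C=C1\CCOC1O | intermediate
18 | (2E)-2-[(3E,7E,11E)-4-{[tert-butyl(dimethyl)silyl]oxymethyl}-8,12,16-trimethylheptadeca-3,7,11,15-tetraen-1-ylidene]butane-1,4-diol | CC(C)=CCC/C(C)=C/CC/C(C)=C/CC/C(CO[Si](C)(C)C(C)(C)C)=C\C/C=C(/CO)CCO | intermediate
19 | 2-[(2R,3R)-3-[(2E,6E,10E)-3-{[tert-butyl(dimethyl)silyl]oxymethyl}-7,11,15-trimethylhexadeca-2,6,10,14-tetraen-1-yl]-2-(hydroxymethyl)oxiran-2-yl]ethan-1-ol | CC(C)=CCC/C(C)=C/CC/C(C)=C/CC/C(CO[Si](C)(C)C(C)(C)C)=C\C[C@H]1O[C@@]1(CO)CCO | intermediate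
20 | 2-[(2R,3R)-3-[(2E,6E,10E)-3-{[tert-butyl(dimethyl)silyl]oxymethyl}-7,11,15-trimethylhexadeca-2,6,10,14-tetraen-1-yl]-2-(hydroxymethyl)oxiran-2-yl]acetaldehyde (formed in the flask) | CC(C)=CCC/C(C)=C/CC/C(C)=C/CC/C(CO[Si](C)(C)C(C)(C)C)=C\C[C@H]1O[C@@]1(CO)CC=O | intermediate
21 | (2R,3R)-2-[(2E,6E,10E)-3-{[tert-butyl(dimethyl)silyl]oxymethyl}-7,11,15-trimethylhexadeca-2,6,10,14-tetraen-1-yl]-1,5-dioxaspiro[2.4]heptan-6-ol (lactol, both C6 epimers, formed in the flask) | CC(C)=CCC/C(C)=C/CC/C(C)=C/CC/C(CO[Si](C)(C)C(C)(C)C)=C\C[C@H]1O[C@@]1(COC2O)C2 | intermediate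
22 | (2R,3R)-2-[(2E,6E,10E)-3-{[tert-butyl(dimethyl)silyl]oxymethyl}-7,11,15-trimethylhexadeca-2,6,10,14-tetraen-1-yl]-1,5-dioxaspiro[2.4]heptan-6-one | CC(C)=CCC/C(C)=C/CC/C(C)=C/CC/C(CO[Si](C)(C)C(C)(C)C)=C\C[C@H]1O[C@@]1(COC2=O)C2 | intermediate
23 | 4-[(1R,3E,7E,11E)-4-{[tert-butyl(dimethyl)silyl]oxymethyl}-1-hydroxy-8,12,16-trimethylheptadeca-3,7,11,15-tetraen-1-yl]furan-2(5H)-one | CC(C)=CCC/C(C)=C/CC/C(C)=C/CC/C(CO[Si](C)(C)C(C)(C)C)=C\C[C@@H](O)C1=CC(=O)OC1 | intermediate
24 | Hippolide C (4-[(1R,3E,7E,11E)-1-hydroxy-4-(hydroxymethyl)-8,12,16-trimethylheptadeca-3,7,11,15-tetraen-1-yl]furan-2(5H)-one) | CC(C)=CCC/C(C)=C/CC/C(C)=C/CC/C(=C\C[C@@H](O)C1=CC(=O)OC1)CO | target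

## Step count and risks

Total step count: 13. Longest linear sequence: 12 steps (farnesol through steps 1–4 and 6–13); the propargyl alcohol branch (step 5) joins at step 6.

Steps most likely to fail:

1. Step 10 (key step). The 1,4-diol, and later the epoxy diol, may sequester the titanium, which would slow turnover and erode enantioface selection. Delivery through the homoallylic C1 hydroxyl may compete, and the 2,2-disubstituted oxirane may be opened on the Lewis acid. Fallback: the C1 hydroxyl is masked before the epoxidation, setting out from lactone 16 and returning at epoxy diol 19. Aminolysis of 16 with Me(MeO)NH·HCl and AlMe3 should give the hydroxy Weinreb amide F1, and TESCl with imidazole the triethylsilyl ether F2. Reduction with iBu2AlH at −78 °C should give the enal F3, and NaBH4 with CeCl3·7H2O the mono-protected allylic alcohol F4, a plain 2,3-disubstituted (E)-allylic alcohol with a single free hydroxyl. Catalytic Ti(OiPr)4, D-(−)-diisopropyl tartrate and tBuOOH should then give the epoxy alcohol F5. PPTS in MeOH at 0 °C removes the triethylsilyl group in the presence of the TBS ether and returns 19.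

2. Step 8. The C4 ruthenium alkylidene may close a seven-membered ring onto C10=C11, which the cis arrangement of C5 and C8 on C6=C7 permits. Turnover with the hindered, electron-poor lactone may also stall, or the skipped diene may isomerise. Fallback: the C3=C4 bond is made by Wittig olefination without metathesis, setting out from bromide 6 (as its Grignard reagent 10) and returning at lactone 16. Commercial 2-(but-3-yn-1-yloxy)oxane is hydroxymethylated (n-BuLi, paraformaldehyde) to 5-(oxan-2-yloxy)pent-2-yn-1-ol F6. Carbomagnesiation with 10 as in step 6 should give the THP-protected allylic alcohol F7, and TBSCl with imidazole the silyl ether F8. MgBr2·OEt2 in Et2O removes the THP group to give the homoallylic alcohol F9, and buffered Dess–Martin periodinane should give the β,γ-unsaturated aldehyde F10. F10 is used at once with 3-(triphenylphosphoranylidene)oxolan-2-one in CH2Cl2, and the stabilised ylide should give the E-alkylidene lactone 16.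

3. Step 6. The CuI-catalysed addition of a primary alkyl Grignard reagent may be sluggish, may attack the wrong alkyne carbon, or may deprotonate the doubly activated C5 methylene of the skipped enyne. Fallback: the C7–C8 bond is made by cross-coupling, setting out from enynol 9 and borane 4 (from tetraene 3) and returning at dienol 13; the oxidative half of step 3 and step 4 then fall away. Hydroxyl-directed trans-hydrostannation of 9 ([Cp*RuCl]4, Bu3SnH, CH2Cl2) should give (2Z)-2-(tributylstannyl)hexa-2,5-dien-1-ol F11. Iodine converts it with retention to (2Z)-2-iodohexa-2,5-dien-1-ol F12. B-alkyl Suzuki–Miyaura coupling of F12 with 4 (PdCl2(dppf), AsPh3, Cs2CO3, DMF/THF/H2O, rt) should give 13 with retention at the alkenyl carbon.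

Further compounds
F1 | step 10 | (2E,5E,9E,13E)-6-{[tert-butyl(dimethyl)silyl]oxymethyl}-2-(2-hydroxyethyl)-N-methoxy-N,10,14,18-tetramethylnonadeca-2,5,9,13,17-pentaenamide | CC(C)=CCC/C(C)=C/CC/C(C)=C/CC/C(CO[Si](C)(C)C(C)(C)C)=C\C/C=C(\CCO)C(=O)N(C)OC
F2 | step 10 | (2E,5E,9E,13E)-6-{[tert-butyl(dimethyl)silyl]oxymethyl}-N-methoxy-N,10,14,18-tetramethyl-2-[2-(triethylsilyloxy)ethyl]nonadeca-2,5,9,13,17-pentaenamide | CC(C)=CCC/C(C)=C/CC/C(C)=C/CC/C(CO[Si](C)(C)C(C)(C)C)=C\C/C=C(\CCO[Si](CC)(CC)CC)C(=O)N(C)OC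
F3 | step 10 | (2E,5E,9E,13E)-6-{[tert-butyl(dimethyl)silyl]oxymethyl}-10,14,18-trimethyl-2-[2-(triethylsilyloxy)ethyl]nonadeca-2,5,9,13,17-pentaenal | CC(C)=CCC/C(C)=C/CC/C(C)=C/CC/C(CO[Si](C)(C)C(C)(C)C)=C\C/C=C(\CCO[Si](CC)(CC)CC)C=O
F4 | step 10 | (2E,5E,9E,13E)-6-{[tert-butyl(dimethyl)silyl]oxymethyl}-10,14,18-trimethyl-2-[2-(triethylsilyloxy)ethyl]nonadeca-2,5,9,13,17-pentaen-1-ol | CC(C)=CCC/C(C)=C/CC/C(C)=C/CC/C(CO[Si](C)(C)C(C)(C)C)=C\C/C=C(\CCO[Si](CC)(CC)CC)CO
F5 | step 10 | [(2R,3R)-3-[(2E,6E,10E)-3-{[tert-butyl(dimethyl)silyl]oxymethyl}-7,11,15-trimethylhexadeca-2,6,10,14-tetraen-1-yl]-2-[2-(triethylsilyloxy)ethyl]oxiran-2-yl]methanol | CC(C)=CCC/C(C)=C/CC/C(C)=C/CC/C(CO[Si](C)(C)C(C)(C)C)=C\C[C@H]1O[C@@]1(CO)CCO[Si](CC)(CC)CC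
F6 | step 8 | 5-(oxan-2-yloxy)pent-2-yn-1-ol | OCC#CCCOC1CCCCO1
F7 | step 8 | (2E)-5-(oxan-2-yloxy)-2-[(3E,7E)-4,8,12-trimethyltrideca-3,7,11-trien-1-yl]pent-2-en-1-ol | CC(C)=CCC/C(C)=C/CC/C(C)=C/CC/C(CO)=C\CCOC1CCCCO1
F8 | step 8 | tert-butyl(dimethyl){[(2E)-5-(oxan-2-yloxy)-2-[(3E,7E)-4,8,12-trimethyltrideca-3,7,11-trien-1-yl]pent-2-en-1-yl]oxy}silane | CC(C)=CCC/C(C)=C/CC/C(C)=C/CC/C(CO[Si](C)(C)C(C)(C)C)=C\CCOC1CCCCO1
F9 | step 8 | (3E,7E,11E)-4-{[tert-butyl(dimethyl)silyl]oxymethyl}-8,12,16-trimethylheptadeca-3,7,11,15-tetraen-1-ol | CC(C)=CCC/C(C)=C/CC/C(C)=C/CC/C(CO[Si](C)(C)C(C)(C)C)=C\CCO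
F10 | step 8 | (3E,7E,11E)-4-{[tert-butyl(dimethyl)silyl]oxymethyl}-8,12,16-trimethylheptadeca-3,7,11,15-tetraenal | CC(C)=CCC/C(C)=C/CC/C(C)=C/CC/C(CO[Si](C)(C)C(C)(C)C)=C\CC=O
F11 | step 6 | (2Z)-2-(tributylstannyl)hexa-2,5-dien-1-ol | C=CC/C=C(\[Sn](CCCC)(CCCC)CCCC)CO
F12 | step 6 | (2Z)-2-iodohexa-2,5-dien-1-ol | C=CC/C=C(\I)CO
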